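## Retrosynthetic overview

1. Target 11 comes from Cbz-dihydropyridine 9 by one-pot hydrogenation, hydrogenolysis and reductive N-methylation; the piperidine is a saturated, dearomatised pyridine.
2. 9 comes from a nickel-catalysed enantioselective dearomative C2-arylation of pyridine (as its N-Cbz-pyridinium salt) with the C6-zinc reagent of protected (2S)-naringenin. This one step forms the aryl–piperidine bond and the (R) centre.
3. The arylzinc comes from 6-iodo-5-O-acetyl-7,4'-di-O-benzylnaringenin, made by 5-OH-directed iodination after Mitsunobu benzylation of (2S)-naringenin, which supplies C2 (S).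
4. Ring order: chromanone rings A, C and B arrive intact in naringenin; the nitrogen ring enters as pyridine, is dearomatised in the key step and saturated last.

Assumption: (2S)-naringenin of at least 98% ee is used (checked by chiral HPLC and recrystallised if needed), and the phosphoramidite antipode that gives the (2R) adduct is fixed by one test run.

## Route

Step 1
Reactants: 1 (2S)-naringenin
Product: 2 (2S)-7-(benzyloxy)-2-[4-(benzyloxy)phenyl]-5-hydroxychroman-4-one
Conditions: BnOH (2.3 equiv), PPh3 (2.4 equiv), DIAD (2.4 equiv), THF, 0 °C to rt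
Reagents that add atoms: benzyl alcohol, OCc1ccccc1
Why: Mitsunobu etherification alkylates only the two acidic, non-chelated phenols (7-OH and 4'-OH) and leaves the hydrogen-bonded 5-OH, and because no base is used the base-labile C2 centre stays (S).

Step 2
Reactants: 2 (2S)-7-(benzyloxy)-2-[4-(benzyloxy)phenyl]-5-hydroxychroman-4-one
Product: 3 (2S)-7-(benzyloxy)-2-[4-(benzyloxy)phenyl]-5-hydroxy-6-iodochroman-4-one
Conditions: NIS (1.05 equiv), DMF, 0 °C to rt, dark
Reagents that add atoms: N-iodosuccinimide, O=C1CCC(=O)N1I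
Why: Electrophilic aromatic iodination under neutral conditions is steered by the free chelated 5-OH to its ortho carbon C6 (the 5-OH/7-OR pattern), with the site confirmed by HMBC from the 5-OH proton, and C2 is not touched.

Step 3
Reactants: 3 (2S)-7-(benzyloxy)-2-[4-(benzyloxy)phenyl]-5-hydroxy-6-iodochroman-4-one
Product: 4 (2S)-7-(benzyloxy)-2-[4-(benzyloxy)phenyl]-6-iodo-4-oxochroman-5-yl acetate
Conditions: Ac2O (3 equiv), pyridine (5 equiv), DMAP (0.1 equiv), CH2Cl2, 0 °C to rt
Reagents that add atoms: acetic anhydride, CC(=O)OC(C)=O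
Why: DMAP-catalysed O-acylation removes the only acidic proton before organozinc chemistry and places an acetoxy group ortho to the iodide, where it will direct and speed zinc insertion.

Step 4
Reactants: 4 (2S)-7-(benzyloxy)-2-[4-(benzyloxy)phenyl]-6-iodo-4-oxochroman-5-yl acetate; 5 pyridine
Product: 9 benzyl (2R)-2-[(2S)-7-(benzyloxy)-2-[4-(benzyloxy)phenyl]-5-hydroxy-4-oxochroman-6-yl]-2H-pyridine-1-carboxylate, via arylzinc iodide 6 (not isolated), via N-Cbz-pyridinium chloride 7 (not isolated), via O-acetyl dihydropyridine 8 (not isolated)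
Conditions: Zn dust (3 equiv, activated by BrCH2CH2Br/TMSCl), LiCl (1.5 equiv), THF, 25–40 °C; add slowly to 5 (3.0 equiv) + CbzCl (2.8 equiv) pre-stirred in THF at 0 °C, Ni(acac)2 (10 mol%), BINOL-derived bis(1-phenylethyl)amine phosphoramidite (20 mol%, whichever enantiomer gives 2R; both 1-phenylethyl stereocentres have the opposite CIP descriptor to the BINOL axis), −40 to −20 °C; aq. NH4Cl work-up; then n-BuNH2 (3 equiv), THF, 0 °C
Reagents that add atoms: benzyl chloroformate, O=C(Cl)OCc1ccccc1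
Why: Directed ortho insertion of zinc next to the acetoxy group gives a ketone-tolerant arylzinc that adds to C2 of the N-acylpyridinium ion in a nickel–phosphoramidite-catalysed enantioselective dearomative arylation (Negishi-type coupling after oxidative addition of zerovalent nickel to the pyridinium), in which the ligand selects the pyridinium face and so sets the new centre as (R) while the remote (2S) centre is untouched, and aminolysis of the aryl acetate then frees the 5-OH.

Step 5
Reactants: 9 benzyl (2R)-2-[(2S)-7-(benzyloxy)-2-[4-(benzyloxy)phenyl]-5-hydroxy-4-oxochroman-6-yl]-2H-pyridine-1-carboxylate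
Product: 11 (2S)-5,7-dihydroxy-2-(4-hydroxyphenyl)-6-[(2R)-1-methylpiperidin-2-yl]chroman-4-one, via nor-amine 10 (not isolated)
Conditions: H2 (1 atm), 10% Pd/C, EtOAc–MeOH 1:1, rt, until only 10 is seen by LC-MS; then 37% aq. HCHO (1.1 equiv), H2 (1 atm), rt
Reagents that add atoms: formaldehyde, C=O
Why: Catalytic hydrogenation saturates both ring C=C bonds and hydrogenolyses the Cbz and the two O-benzyl groups without touching either stereocentre, and the freed secondary amine is then N-methylated by reductive amination with one equivalent of formaldehyde under the same hydrogen atmosphere.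

## Compound list

1 | (2S)-naringenin, (2S)-5,7-dihydroxy-2-(4-hydroxyphenyl)chroman-4-one | Oc1cc2c(c(O)c1)C(=O)C[C@@H](c1ccc(O)cc1)O2 | starting material
2 | (2S)-7-(benzyloxy)-2-[4-(benzyloxy)phenyl]-5-hydroxychroman-4-one | O(Cc1ccccc1)c1cc2c(c(O)c1)C(=O)C[C@@H](c1ccc(OCc3ccccc3)cc1)O2 | intermediate
3 | (2S)-7-(benzyloxy)-2-[4-(benzyloxy)phenyl]-5-hydroxy-6-iodochroman-4-one | Ic1c(OCc2ccccc2)cc2c(c1O)C(=O)C[C@@H](c1ccc(OCc3ccccc3)cc1)O2 | intermediate
4 | (2S)-7-(benzyloxy)-2-[4-(benzyloxy)phenyl]-6-iodo-4-oxochroman-5-yl acetate | Ic1c(OCc2ccccc2)cc2c(c1OC(C)=O)C(=O)C[C@@H](c1ccc(OCc3ccccc3)cc1)O2 | intermediate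
5 | pyridine | c1ccncc1 | starting material
6 | [(2S)-5-acetoxy-7-(benzyloxy)-2-[4-(benzyloxy)phenyl]-4-oxochroman-6-yl]zinc iodide (LiCl complex in THF) | I[Zn]c1c(OCc2ccccc2)cc2c(c1OC(C)=O)C(=O)C[C@@H](c1ccc(OCc3ccccc3)cc1)O2 | intermediate
7 | 1-(benzyloxycarbonyl)pyridinium chloride | O=C(OCc1ccccc1)[n+]1ccccc1.[Cl-] | intermediate
8 | benzyl (2R)-2-[(2S)-5-acetoxy-7-(benzyloxy)-2-[4-(benzyloxy)phenyl]-4-oxochroman-6-yl]-2H-pyridine-1-carboxylate | O=C(OCc1ccccc1)N1C=CC=C[C@@H]1c1c(OCc2ccccc2)cc2c(c1OC(C)=O)C(=O)C[C@@H](c1ccc(OCc3ccccc3)cc1)O2 | intermediate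
9 | benzyl (2R)-2-[(2S)-7-(benzyloxy)-2-[4-(benzyloxy)phenyl]-5-hydroxy-4-oxochroman-6-yl]-2H-pyridine-1-carboxylate | O=C(OCc1ccccc1)N1C=CC=C[C@@H]1c1c(OCc2ccccc2)cc2c(c1O)C(=O)C[C@@H](c1ccc(OCc3ccccc3)cc1)O2 | intermediate
10 | (2S)-5,7-dihydroxy-2-(4-hydroxyphenyl)-6-[(2R)-piperidin-2-yl]chroman-4-one | N1CCCC[C@@H]1c1c(O)cc2c(c1O)C(=O)C[C@@H](c1ccc(O)cc1)O2 | intermediate
11 | (2S)-5,7-dihydroxy-2-(4-hydroxyphenyl)-6-[(2R)-1-methylpiperidin-2-yl]chroman-4-one | CN1CCCC[C@@H]1c1c(O)cc2c(c1O)C(=O)C[C@@H](c1ccc(O)cc1)O2 | target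

## Step count

Total steps: 5. Longest linear sequence: 5 steps, from (2S)-naringenin; pyridine enters at step 4.

## Steps most likely to fail

**Step 4, the dearomative arylation.** The arylzinc is flanked by two oxygen substituents and is used as the limiting partner, which is outside the demonstrated scope of this reaction. Slow transmetalation, attack at C4 of the pyridinium and low facial selectivity are all possible. Because the flavanone centre is already fixed, a wrong-face adduct is a diastereomer and can be removed by chromatography or crystallisation.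

The fallback sets out from 4 and comes back at 10. It keeps the dearomatisation but splits bond formation and stereocontrol. Negishi coupling of 4 with 2-pyridylzinc bromide (2-PyZnBr; Pd(PPh3)4, THF, 60 °C) gives the 6-(pyridin-2-yl)chromanone acetate F1. Benzyl bromide in MeCN at 70 °C gives the N-benzylpyridinium bromide F2. Asymmetric hydrogenation ([Ir(cod)Cl]2, the SynPhos enantiomer that gives R, H2 40 bar, toluene–CH2Cl2, then NaHCO3 wash) gives the (R)-N-benzylpiperidine acetate F3. n-BuNH2 in THF at 0 °C gives the N-benzylpiperidine phenol F4. H2 over Pd/C then removes the N- and O-benzyl groups to give 10, which is methylated as in step 5.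

**Step 5, the one-pot endgame.** The risks are alkene migration on palladium before saturation (which would erode the piperidine centre), hydrogenolysis of the electron-rich benzylic C–N bond, and reaction of formaldehyde with the unprotected phloroglucinol ring. The free-base product should be kept below 30 °C and away from base, since 5-hydroxyflavanones with a free 4'-OH epimerise at C2 through ring opening.

The fallback sets out from 9 and comes back at 11. It puts the methyl group on before the phenols are unmasked and ends without palladium. H2 over Pd/C poisoned with pyridine (0.5 equiv) saturates the ring and removes only the Cbz group, giving the di-O-benzyl secondary amine F5. Aqueous HCHO with NaBH(OAc)3 in ClCH2CH2Cl gives the di-O-benzyl N-methylpiperidine F6. BCl3 with pentamethylbenzene in CH2Cl2 at −78 °C cleaves both benzyl ethers to give 11.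

**Step 2, the C6 iodination.** C8 is para to the 5-OH and equally activated, so 8-iodo and 6,8-diiodo products may compete.

The fallback sets out from 2 and comes back at 10. It uses a traceless blocking group instead of relying on the directing effect. NBS in MeCN at −30 °C brominates para to the 5-OH to give the 8-bromo phenol F7. NIS in DMF can then only reach C6 and gives the 8-bromo-6-iodo phenol F8. Ac2O, pyridine and DMAP give the 8-bromo-6-iodo acetate F9. Zn and LiCl insert only into the C–I bond next to the acetate to give the 8-bromo arylzinc iodide F10. The nickel-catalysed arylation of 7, run cold so the aryl bromide is not touched, gives the 8-bromo O-acetyl dihydropyridine F11. n-BuNH2 gives the 8-bromo dihydropyridine phenol F12. H2 over Pd/C with NaOAc (1.5 equiv) then removes the bromine together with the Cbz and benzyl groups and saturates the ring to give 10, which is methylated as in step 5.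

## Further compounds

F1 | step 4 | (2S)-7-(benzyloxy)-2-[4-(benzyloxy)phenyl]-4-oxo-6-(pyridin-2-yl)chroman-5-yl acetate | n1ccccc1-c1c(OCc2ccccc2)cc2c(c1OC(C)=O)C(=O)C[C@@H](c1ccc(OCc3ccccc3)cc1)O2
F2 | step 4 | 1-benzyl-2-[(2S)-5-acetoxy-7-(benzyloxy)-2-[4-(benzyloxy)phenyl]-4-oxochroman-6-yl]pyridinium bromide | [Br-].c1ccccc1C[n+]1ccccc1-c1c(OCc2ccccc2)cc2c(c1OC(C)=O)C(=O)C[C@@H](c1ccc(OCc3ccccc3)cc1)O2
F3 | step 4 | (2S)-7-(benzyloxy)-2-[4-(benzyloxy)phenyl]-6-[(2R)-1-benzylpiperidin-2-yl]-4-oxochroman-5-yl acetate | c1ccccc1CN1CCCC[C@@H]1c1c(OCc2ccccc2)cc2c(c1OC(C)=O)C(=O)C[C@@H](c1ccc(OCc3ccccc3)cc1)O2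
F4 | step 4 | (2S)-7-(benzyloxy)-2-[4-(benzyloxy)phenyl]-6-[(2R)-1-benzylpiperidin-2-yl]-5-hydroxychroman-4-one | c1ccccc1CN1CCCC[C@@H]1c1c(OCc2ccccc2)cc2c(c1O)C(=O)C[C@@H](c1ccc(OCc3ccccc3)cc1)O2
F5 | step 5 | (2S)-7-(benzyloxy)-2-[4-(benzyloxy)phenyl]-5-hydroxy-6-[(2R)-piperidin-2-yl]chroman-4-one | N1CCCC[C@@H]1c1c(OCc2ccccc2)cc2c(c1O)C(=O)C[C@@H](c1ccc(OCc3ccccc3)cc1)O2
F6 | step 5 | (2S)-7-(benzyloxy)-2-[4-(benzyloxy)phenyl]-5-hydroxy-6-[(2R)-1-methylpiperidin-2-yl]chroman-4-one | CN1CCCC[C@@H]1c1c(OCc2ccccc2)cc2c(c1O)C(=O)C[C@@H](c1ccc(OCc3ccccc3)cc1)O2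
F7 | step 2 | (2S)-7-(benzyloxy)-2-[4-(benzyloxy)phenyl]-8-bromo-5-hydroxychroman-4-one | Oc1cc(OCc2ccccc2)c(Br)c2c1C(=O)C[C@@H](c1ccc(OCc3ccccc3)cc1)O2
F8 | step 2 | (2S)-7-(benzyloxy)-2-[4-(benzyloxy)phenyl]-8-bromo-5-hydroxy-6-iodochroman-4-one | Ic1c(OCc2ccccc2)c(Br)c2c(c1O)C(=O)C[C@@H](c1ccc(OCc3ccccc3)cc1)O2
F9 | step 2 | (2S)-7-(benzyloxy)-2-[4-(benzyloxy)phenyl]-8-bromo-6-iodo-4-oxochroman-5-yl acetate | Ic1c(OCc2ccccc2)c(Br)c2c(c1OC(C)=O)C(=O)C[C@@H](c1ccc(OCc3ccccc3)cc1)O2
F10 | step 2 | [(2S)-5-acetoxy-7-(benzyloxy)-2-[4-(benzyloxy)phenyl]-8-bromo-4-oxochroman-6-yl]zinc iodide | I[Zn]c1c(OCc2ccccc2)c(Br)c2c(c1OC(C)=O)C(=O)C[C@@H](c1ccc(OCc3ccccc3)cc1)O2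
F11 | step 2 | benzyl (2R)-2-[(2S)-5-acetoxy-7-(benzyloxy)-2-[4-(benzyloxy)phenyl]-8-bromo-4-oxochroman-6-yl]-2H-pyridine-1-carboxylate | O=C(OCc1ccccc1)N1C=CC=C[C@@H]1c1c(OCc2ccccc2)c(Br)c2c(c1OC(C)=O)C(=O)C[C@@H](c1ccc(OCc3ccccc3)cc1)O2
F12 | step 2 | benzyl (2R)-2-[(2S)-7-(benzyloxy)-2-[4-(benzyloxy)phenyl]-8-bromo-5-hydroxy-4-oxochroman-6-yl]-2H-pyridine-1-carboxylate | O=C(OCc1ccccc1)N1C=CC=C[C@@H]1c1c(OCc2ccccc2)c(Br)c2c(c1O)C(=O)C[C@@H](c1ccc(OCc3ccccc3)cc1)O2
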